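## Analysis of the target

The target is the 7-O-(3-methylbut-2-enyl) ether of (2R,3R)-taxifolin. It is a chroman-4-one (ring C fused to ring A) with a 3,4-dihydroxyphenyl group (ring B) on C2, a hydroxyl on C3, a free hydroxyl on C5 that is hydrogen-bonded to the C4 carbonyl, and the prenyl ether on C7. The only stereocentres are C2 and C3; they are adjacent, H2 and H3 are trans (aryl and hydroxyl both equatorial, the thermodynamically preferred relation), and the absolute configuration is 2R,3R.

The α-ketol beside a benzylic aryl ether is the main liability. Base can open ring C by expelling the O1 phenoxide from the C3/C4 enolate, which scrambles both centres and leads on to flavonol or aurone-type products. The catechol is easily oxidised. The prenyl ether excludes hydrogenolysis, strong acid, heat and any oxidant for electron-rich alkenes once it is in place. Of the five hydroxyls exactly one, O7, must be alkylated.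

The difficulty is therefore twofold: fixing two contiguous centres in the absolute sense on a scaffold where both C2 and C4 are benzylic and ionise readily, and sequencing protection so that the prenyl group meets none of the reactions it cannot survive.

The strategy rests on one structural feature. C3 and C4 both carry oxygen, so they can come from a C3=C4 alkene of a 2H-chromene whose single stereocentre, C2, is set by asymmetric catalysis and then steers an oxidant to the opposite face. C4 becomes the only benzylic carbinol, activated by O1, O5 and O7 of ring A, and can be oxidised selectively to the ketone.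

## Retrosynthetic reasoning

**18 ⇒ 17 (O–Si bonds of ring B).** The catechol is unmasked last. Silyl ethers are chosen because they survive hydrogenolysis and mild carbonate base and come off with buffered fluoride, which touches neither the prenyl ether nor the ketol.

**17 ⇒ 15 + 16 (O7–C bond of the prenyl ether).** The prenyl alkene would be dihydroxylated in the key step and reduced during debenzylation, so it enters after both. In 15 the choice of oxygen is settled by the structure: ring B is silylated, O5 is tied up in the hydrogen bond to C4=O, O3 is an ordinary alcohol, and O7 is the one acidic, unhindered phenol.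

**15 ⇒ 14 (benzyl ethers on O5 and O7).** Ring A needs protection that withstands an ylide, an organolithium base, a ruthenium carbene and two oxidations, and that is orthogonal to the ring B silyl ethers. Benzyl ethers meet this and leave by hydrogenolysis, the one reduction the molecule tolerates before the prenyl group is present.

**14 ⇒ 13 (C4 carbonyl from the C4 carbinol).** Keeping C4 as an alcohol until the stereocentres exist means that no base-sensitive ketol is carried through the early steps. The forward reaction must oxidise the benzylic C4–OH and leave the non-benzylic C3–OH alone. The C4 configuration is irrelevant because it is destroyed here.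

**13 ⇒ 12 (C3–O and C4–O bonds).** Both oxygens are removed together to reveal the C3=C4 alkene of flav-3-ene 12. This turns a two-stereocentre problem into a one-stereocentre problem. The forward syn-dihydroxylation must take the face opposite the C2 aryl group, which places O3 trans to ring B.

**12 ⇒ 11 (C3=C4 bond).** The ring C alkene is cut by a metathesis transform to two terminal alkenes, an aryl vinyl group and an allylic ether. Ring closure then happens under neutral conditions, with no acid or base near the ionisable C2–O bond, and no stereochemistry is at stake.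

**11 ⇒ 4 + 9 (O1–C2 bond).** This is where the single stereocentre is created. An iridium-catalysed allylic substitution of the linear, achiral cinnamyl carbonate 9 by the phenoxide of 4 forms the branched aryl allyl ether and sets C2 in the same event. Cutting C2–aryl or C2–C3 instead would need a preformed chiral fragment.

**4 ⇒ 3 ⇒ 1 + 2 (ring A fragment).** The vinyl group comes from the formyl group by methylenation. The benzyl ethers are placed by partial alkylation of 1, where the hydroxyl that stays free is the one chelated to the aldehyde, exactly the oxygen that becomes O1.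

**9 ⇒ 8 ⇒ 7 ⇒ 6 ⇒ 5 (ring B fragment).** The carbonate comes from the allylic alcohol 8, that from the cinnamate 7 by reduction, and 7 from the silylated aldehyde 6 by an E-selective two-carbon olefination.

## Alternatives that were turned down

**Alternative 1: Friedel–Crafts closure of ring C.**
- Disconnection: the C4–C4a aryl ketone bond.
- Forward key step: the open-chain acid (2R,3R)-2-(benzyloxy)-3-[3,4-bis(benzyloxy)phenyl]-3-[3,5-bis(benzyloxy)phenoxy]propanoic acid A2 is activated as a mixed anhydride with a perfluorinated anhydride and acylates its own phloroglucinol ring to give (2R,3R)-penta-O-benzyltaxifolin A1.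
- For: the two positions ortho to the ether oxygen are equivalent, so there is no regiochemical question. Both stereocentres can be installed on an acyclic cinnamate by a catalyst-controlled dihydroxylation. The ketone arrives in the correct oxidation state.
- Against: the acylium ion of A2 carries an α-alkoxy group, and such ions lose CO easily. The C–O bond to the phloroglucinol oxygen is a benzylic ether at an electron-rich carbon and can ionise under the acidic, dehydrating conditions, with loss of the phenol, racemisation or elimination. Making that ether with defined configuration means a displacement at an electron-rich benzylic carbinol, which tends towards SN1. A1 carries five identical benzyl groups, so their removal exposes all five hydroxyls at once and the prenyl group must then find O7 in competition with the catechol.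
- Comparison: this route is stronger on how the stereocentres are set (reagent control on an open chain) and needs no C4 oxidation. The chosen route offers instead a neutral ring closure that never exposes the C2–O bond to acid, and orthogonal ring A and ring B protection that makes the O7 alkylation unambiguous. Step counts are similar.

**Alternative 2: ortho-quinone methide oxa-Diels–Alder.**
- Disconnection: O1–C2 and C3–C4 together, so ring C comes from a [4+2] union of a ring A fragment and a ring B fragment.
- Forward key step: 2,6-dihydroxy-4-(3-methylbut-2-enyloxy)benzaldehyde A4, an orthoformate and a chiral phosphoric acid generate an α-methoxy ortho-quinone methide, which adds to (E)-2-[3,4-bis(tert-butyldimethylsilyloxy)phenyl]vinyl acetate A5 to give the 2,3-trans-3-acetoxy-4-methoxyflavan A3.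
- For: it is the most convergent plan. Two bonds, the ring and both stereocentres form in one step from two small pieces. The prenyl ether is present from the start, O5 and O7 are differentiated without protecting groups, and the route is the shortest.
- Against: the regiochemistry depends on which donor of A5 dominates. The aryl group must outweigh the acetoxy group, otherwise O1 bonds to the acetoxy carbon and an isoflavan-type acetal results. The prenyl group, a trisubstituted electron-rich alkene and an acid-labile allyl ether, shares the flask with a strong Brønsted acid and an electrophilic quinone methide. A4 has a second free hydroxyl that can bind the catalyst in a second way, so enantiofacial control is uncertain. After the cycloaddition, the 4-methoxy group of A3 still has to become a ketone and the acetate has to be removed from a base-sensitive ketol, which costs several steps.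
- Comparison: this alternative is clearly stronger in convergence and step count. The chosen route offers steps whose regiochemical and stereochemical outcomes can each be predicted from a well-explored reaction class, with C2 set first by a catalyst and C3 set relative to it.

**Alternative 3: ring A built last.**
- Disconnection: C4a–C5 and C8–C8a, so the aromatic ring is assembled on a stereodefined dihydropyranone that already carries ring B.
- Forward key step: 1-methoxy-1-(trimethylsilyloxy)-3-(3-methylbut-2-enyloxy)buta-1,3-diene A8 adds across the brominated enone bond of (2R,3R)-5-bromo-3-(tert-butyldimethylsilyloxy)-2-[3,4-bis(tert-butyldimethylsilyloxy)phenyl]-2,3-dihydropyran-4-one A7. An amine base then removes HBr and methanol to aromatise, giving (2R,3R)-3,3',4'-tris-O-(tert-butyldimethylsilyl)-7-O-prenyltaxifolin A6.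
- For: the oxygen pattern of ring A emerges already differentiated (free chelated 5-OH, prenyl on O7). No benzyl groups and no hydrogenolysis are needed. The polarity of the diene fixes the regiochemistry, and the stereocentres are not touched by the key step.
- Against: A7 is itself a demanding target. It needs an enantioselective construction of a trans-2-aryl-3-oxy-dihydropyranone and then α-bromination, so the stereochemical problem is only moved. A7 is a vinylogous ester and a poor dienophile. A8 is a hydrolytically fragile ketene acetal. The amine step acts on an adduct whose C3 centre is α to the ketone, so epimerisation or elimination is possible. The step count is the highest of the four plans.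
- Comparison: this alternative is stronger on differentiating O5 from O7 without protecting groups. The chosen route buys ring A intact, gets the same differentiation from the chelated 5-hydroxyl, and sets both stereocentres in two catalytic steps.

Key step: step 9

Remark on the chemistry: the (Sa,Sc,Sc) enantiomer of the binaphthyl phosphoramidite is assumed to deliver the (S)-configured branched ether from an (E)-cinnamyl carbonate and an aryloxide. If the opposite sense is found, the mirror-image ligand is used and nothing else changes.

## Route

Step 1
Reactants: 1 2,4,6-trihydroxybenzaldehyde; 2 benzyl bromide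
Product: 3 2,4-bis(benzyloxy)-6-hydroxybenzaldehyde
Conditions: BnBr (2.1 equiv), K2CO3 (2.2 equiv), DMF, 0 °C to rt
Reagents that add atoms: benzyl bromide (compound 2), BrCc1ccccc1
Why: Williamson etherification; the 4-hydroxyl (para to the formyl group) is the most acidic and reacts first, one ortho hydroxyl follows, and the remaining ortho hydroxyl is held in a hydrogen bond to the aldehyde and is the least nucleophilic, so alkylation should stop at the dibenzyl stage.

Step 2
Reactants: 3 2,4-bis(benzyloxy)-6-hydroxybenzaldehyde
Product: 4 3,5-bis(benzyloxy)-2-vinylphenol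
Conditions: Ph3PCH3Br (2.5 equiv), KOtBu (2.5 equiv), THF, 0 °C to rt; aq. NH4Cl; product kept cold and used promptly
Reagents that add atoms: methyltriphenylphosphonium bromide, C[P+](c1ccccc1)(c1ccccc1)c1ccccc1.[Br-]
Why: Wittig methylenation of a salicylaldehyde; an excess of the unstabilised ylide is used because the phenol consumes one equivalent, and this ylide is reactive enough for the electron-rich aldehyde.

Step 3
Reactants: 5 3,4-dihydroxybenzaldehyde
Product: 6 3,4-bis(tert-butyldimethylsilyloxy)benzaldehyde
Conditions: TBSCl (2.4 equiv), imidazole (5 equiv), DMF, rt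
Reagents that add atoms: tert-butyldimethylsilyl chloride, CC(C)(C)[Si](C)(C)Cl
Why: Standard silylation of both catechol hydroxyls; the aldehyde is inert to these conditions.

Step 4
Reactants: 6 3,4-bis(tert-butyldimethylsilyloxy)benzaldehyde
Product: 7 ethyl (E)-3-[3,4-bis(tert-butyldimethylsilyloxy)phenyl]prop-2-enoate
Conditions: Ph3P=CHCO2Et (1.2 equiv), toluene, 80 °C
Reagents that add atoms: ethyl (triphenylphosphoranylidene)acetate, CCOC(=O)C=P(c1ccccc1)(c1ccccc1)c1ccccc1
Why: Wittig olefination with a stabilised ylide, which is E-selective and needs no added base, so the aryl silyl ethers are not at risk.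

Step 5
Reactants: 7 ethyl (E)-3-[3,4-bis(tert-butyldimethylsilyloxy)phenyl]prop-2-enoate
Product: 8 (E)-3-[3,4-bis(tert-butyldimethylsilyloxy)phenyl]prop-2-en-1-ol
Conditions: i-Bu2AlH (2.5 equiv), CH2Cl2, −78 °C; potassium sodium tartrate work-up
Reagents that add atoms: none
Why: 1,2-Reduction of an α,β-unsaturated ester to the allylic alcohol by diisobutylaluminium hydride; the alkene geometry and the silyl ethers are retained.

Step 6
Reactants: 8 (E)-3-[3,4-bis(tert-butyldimethylsilyloxy)phenyl]prop-2-en-1-ol
Product: 9 (E)-3-[3,4-bis(tert-butyldimethylsilyloxy)phenyl]prop-2-en-1-yl methyl carbonate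
Conditions: ClCO2Me (1.5 equiv), pyridine (3 equiv), CH2Cl2, 0 °C
Reagents that add atoms: methyl chloroformate, COC(=O)Cl
Why: Acylation of a primary allylic alcohol to the methyl carbonate, the standard leaving group for iridium-catalysed allylic substitution.

Step 7
Reactants: 4 3,5-bis(benzyloxy)-2-vinylphenol; 9 (E)-3-[3,4-bis(tert-butyldimethylsilyloxy)phenyl]prop-2-en-1-yl methyl carbonate
Product: 11 (S)-1-[3,4-bis(tert-butyldimethylsilyloxy)phenyl]prop-2-en-1-yl 3,5-bis(benzyloxy)-2-vinylphenyl ether, via lithium 3,5-bis(benzyloxy)-2-vinylphenoxide 10 (not isolated)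
Conditions: 4 (1.5 equiv), n-BuLi (1.5 equiv), THF, 0 °C; then 9 (1.0 equiv), [Ir(cod)Cl]2 (2 mol%), (Sa,Sc,Sc)-O,O'-(1,1'-binaphthyl-2,2'-diyl)-N,N-bis(1-phenylethyl)phosphoramidite (4 mol%, pre-activated with n-PrNH2), THF, rt to 40 °C, stopped at full conversion
Reagents that add atoms: none
Why: Iridium-catalysed asymmetric allylic etherification: the cyclometalated iridium phosphoramidite complex ionises the carbonate to an allyl complex, and the aryloxide attacks the aryl-substituted terminus to give the branched ether. The ligand fixes the configuration of the new centre (the later C2) as S; electron-rich cinnamyl carbonates and ortho-substituted aryloxides belong to the known scope.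

Step 8
Reactants: 11 (S)-1-[3,4-bis(tert-butyldimethylsilyloxy)phenyl]prop-2-en-1-yl 3,5-bis(benzyloxy)-2-vinylphenyl ether
Product: 12 (2S)-5,7-bis(benzyloxy)-2-[3,4-bis(tert-butyldimethylsilyloxy)phenyl]-2H-chromene
Conditions: second-generation Grubbs catalyst RuCl2(=CHPh)(H2IMes)(PCy3) (5 mol%), CH2Cl2 (0.01 M), 40 °C, dark
Reagents that add atoms: none
Why: Ring-closing metathesis of an aryl vinyl group with an allylic ether alkene closes the six-membered ring C with loss of ethylene, a known entry to 2-substituted 2H-chromenes. The conditions are neutral, so the C2 centre is untouched; its descriptor stays S because only the partner carbon of the alkene changes.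

Step 9
Reactants: 12 (2S)-5,7-bis(benzyloxy)-2-[3,4-bis(tert-butyldimethylsilyloxy)phenyl]-2H-chromene
Product: 13 (2R,3S,4S)-5,7-bis(benzyloxy)-2-[3,4-bis(tert-butyldimethylsilyloxy)phenyl]chroman-3,4-diol (2,3-trans-3,4-cis)
Conditions: OsO4 (2 mol%, solution in t-BuOH), NMO (1.5 equiv), acetone/THF/H2O, 0 °C to rt, dark; aq. Na2SO3; chromatography on Et3N-deactivated silica
Reagents that add atoms: osmium tetroxide, O=[Os](=O)(=O)=O; N-methylmorpholine N-oxide, C[N+]1([O-])CCOCC1; water, O
Why: Osmium tetroxide adds across the C3=C4 bond in a concerted [3+2] cycloaddition to give a cyclic osmate ester of hexavalent osmium, which is hydrolysed to the diol while the N-oxide returns the metal to the tetroxide (Upjohn dihydroxylation). The closest known reaction type is the osmium-catalysed syn-dihydroxylation of flav-3-enes and other 2-substituted 2H-chromenes. No ring is closed; two C–O bonds form on the same face, so O3 and O4 are cis by mechanism. The new centres C3 (S) and C4 (S) are both controlled by C2: the ring B aryl group shields one face of the nearly flat pyran ring next to C3, and the bulky oxidant adds from the other, so O3 ends trans to the aryl group. The step needs only facial selectivity, which the C2 substituent provides; chemoselectivity is secured because the chromene alkene is the only alkene present, and benzyl and aryl silyl ethers are inert to the neutral conditions. The C2 descriptor changes from S to R only because C3 now outranks the aryl group. Only the C2/C3 relation matters later, since C4 becomes the ketone.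

Step 10
Reactants: 13 (2R,3S,4S)-5,7-bis(benzyloxy)-2-[3,4-bis(tert-butyldimethylsilyloxy)phenyl]chroman-3,4-diol
Product: 14 (2R,3R)-5,7-bis(benzyloxy)-2-[3,4-bis(tert-butyldimethylsilyloxy)phenyl]-3-hydroxychroman-4-one
Conditions: activated MnO2 (15 equiv), CH2Cl2, rt, monitored closely
Reagents that add atoms: none
Why: Chemoselective oxidation of a benzylic alcohol by manganese dioxide; C4–OH is the only benzylic carbinol and is activated by three ring A oxygens, whereas C3–OH is a plain secondary alcohol. The 2,3-trans relation is kept because C2 and C3 are not involved, and C3 reverts to the descriptor R as C4 becomes a carbonyl.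

Step 11
Reactants: 14 (2R,3R)-5,7-bis(benzyloxy)-2-[3,4-bis(tert-butyldimethylsilyloxy)phenyl]-3-hydroxychroman-4-one
Product: 15 (2R,3R)-2-[3,4-bis(tert-butyldimethylsilyloxy)phenyl]-3,5,7-trihydroxychroman-4-one
Conditions: H2 (1 atm), 10% Pd/C, EtOAc, rt
Reagents that add atoms: none
Why: Hydrogenolysis of the two aryl benzyl ethers; in a non-protic solvent the aryl silyl ethers, the electron-rich aryl ketone and the C2–O1 bond should survive.

Step 12
Reactants: 15 (2R,3R)-2-[3,4-bis(tert-butyldimethylsilyloxy)phenyl]-3,5,7-trihydroxychroman-4-one; 16 prenyl bromide (1-bromo-3-methylbut-2-ene)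
Product: 17 (2R,3R)-2-[3,4-bis(tert-butyldimethylsilyloxy)phenyl]-3,5-dihydroxy-7-(3-methylbut-2-enyloxy)chroman-4-one
Conditions: 16 (1.1 equiv), K2CO3 (1.2 equiv), dry acetone, rt
Reagents that add atoms: prenyl bromide (compound 16), CC(C)=CCBr
Why: Williamson etherification of the most acidic phenol; the 7-hydroxyl is para to the carbonyl and unhindered, the 5-hydroxyl is chelated to C4=O and the 3-hydroxyl is not deprotonated by carbonate. The 4'-silyl ether blocks ring opening through a quinone methide.

Step 13
Reactants: 17 (2R,3R)-2-[3,4-bis(tert-butyldimethylsilyloxy)phenyl]-3,5-dihydroxy-7-(3-methylbut-2-enyloxy)chroman-4-one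
Product: 18 (2R,3R)-2-(3,4-dihydroxyphenyl)-3,5-dihydroxy-7-(3-methylbut-2-enyloxy)chroman-4-one (target)
Conditions: HF·pyridine, pyridine, THF, 0 °C to rt
Reagents that add atoms: none
Why: Fluoride cleavage of the two aryl silyl ethers under buffered, weakly acidic conditions, which spare the prenyl ether and avoid the base to which the ketol is sensitive.

## Compound list

1 | 2,4,6-trihydroxybenzaldehyde | O=Cc1c(O)cc(O)cc1O | starting material
2 | benzyl bromide | BrCc1ccccc1 | starting material
3 | 2,4-bis(benzyloxy)-6-hydroxybenzaldehyde | O=Cc1c(O)cc(OCc2ccccc2)cc1OCc1ccccc1 | intermediate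
4 | 3,5-bis(benzyloxy)-2-vinylphenol | C=Cc1c(O)cc(OCc2ccccc2)cc1OCc1ccccc1 | intermediate
5 | 3,4-dihydroxybenzaldehyde | O=Cc1ccc(O)c(O)c1 | starting material
6 | 3,4-bis(tert-butyldimethylsilyloxy)benzaldehyde | O=Cc1ccc(O[Si](C)(C)C(C)(C)C)c(O[Si](C)(C)C(C)(C)C)c1 | intermediate
7 | ethyl (E)-3-[3,4-bis(tert-butyldimethylsilyloxy)phenyl]prop-2-enoate | CCOC(=O)/C=C/c1ccc(O[Si](C)(C)C(C)(C)C)c(O[Si](C)(C)C(C)(C)C)c1 | intermediate
8 | (E)-3-[3,4-bis(tert-butyldimethylsilyloxy)phenyl]prop-2-en-1-ol | OC/C=C/c1ccc(O[Si](C)(C)C(C)(C)C)c(O[Si](C)(C)C(C)(C)C)c1 | intermediate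
9 | (E)-3-[3,4-bis(tert-butyldimethylsilyloxy)phenyl]prop-2-en-1-yl methyl carbonate | COC(=O)OC/C=C/c1ccc(O[Si](C)(C)C(C)(C)C)c(O[Si](C)(C)C(C)(C)C)c1 | intermediate
10 | lithium 3,5-bis(benzyloxy)-2-vinylphenoxide | [Li+].[O-]c1cc(OCc2ccccc2)cc(OCc2ccccc2)c1C=C | intermediate (not isolated)
11 | (S)-1-[3,4-bis(tert-butyldimethylsilyloxy)phenyl]prop-2-en-1-yl 3,5-bis(benzyloxy)-2-vinylphenyl ether | C=Cc1c(OCc2ccccc2)cc(OCc2ccccc2)cc1O[C@H](c1ccc(O[Si](C)(C)C(C)(C)C)c(O[Si](C)(C)C(C)(C)C)c1)C=C | intermediate
12 | (2S)-5,7-bis(benzyloxy)-2-[3,4-bis(tert-butyldimethylsilyloxy)phenyl]-2H-chromene | O(Cc1ccccc1)c1cc(OCc2ccccc2)c2c(c1)O[C@H](c1ccc(O[Si](C)(C)C(C)(C)C)c(O[Si](C)(C)C(C)(C)C)c1)C=C2 | intermediate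
13 | (2R,3S,4S)-5,7-bis(benzyloxy)-2-[3,4-bis(tert-butyldimethylsilyloxy)phenyl]chroman-3,4-diol | O(Cc1ccccc1)c1cc(OCc2ccccc2)c2c(c1)O[C@H](c1ccc(O[Si](C)(C)C(C)(C)C)c(O[Si](C)(C)C(C)(C)C)c1)[C@@H](O)[C@H]2O | intermediate
14 | (2R,3R)-5,7-bis(benzyloxy)-2-[3,4-bis(tert-butyldimethylsilyloxy)phenyl]-3-hydroxychroman-4-one | O(Cc1ccccc1)c1cc(OCc2ccccc2)c2c(c1)O[C@H](c1ccc(O[Si](C)(C)C(C)(C)C)c(O[Si](C)(C)C(C)(C)C)c1)[C@@H](O)C2=O | intermediate
15 | (2R,3R)-2-[3,4-bis(tert-butyldimethylsilyloxy)phenyl]-3,5,7-trihydroxychroman-4-one | Oc1cc(O)c2c(c1)O[C@H](c1ccc(O[Si](C)(C)C(C)(C)C)c(O[Si](C)(C)C(C)(C)C)c1)[C@@H](O)C2=O | intermediate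
16 | prenyl bromide (1-bromo-3-methylbut-2-ene) | CC(C)=CCBr | starting material
17 | (2R,3R)-2-[3,4-bis(tert-butyldimethylsilyloxy)phenyl]-3,5-dihydroxy-7-(3-methylbut-2-enyloxy)chroman-4-one | CC(C)=CCOc1cc(O)c2c(c1)O[C@H](c1ccc(O[Si](C)(C)C(C)(C)C)c(O[Si](C)(C)C(C)(C)C)c1)[C@@H](O)C2=O | intermediate
18 | (2R,3R)-2-(3,4-dihydroxyphenyl)-3,5-dihydroxy-7-(3-methylbut-2-enyloxy)chroman-4-one | CC(C)=CCOc1cc(O)c2c(c1)O[C@H](c1ccc(O)c(O)c1)[C@@H](O)C2=O | target

## Step count and weak points

Total: 13 steps. Longest linear sequence: 11 steps (steps 3 to 13, from 5). The ring A branch (steps 1 and 2) joins at step 7.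

**Step 9 (key step).** The most likely failure is incomplete facial selectivity, because the pyran ring of 12 is nearly flat and the C2 aryl group shields C3 only from one side at a distance. Two further processes can cost material: photochemical or thermal electrocyclic opening of the 2H-chromene, which would erode C2, and ionisation of the product at C4 on acidic silica. Fallback, from 12 to 14: epoxidation with the matched enantiomer of the (salen)MnCl complex of trivalent manganese (Jacobsen–Katsuki epoxidation; NaOCl, 4-phenylpyridine N-oxide, CH2Cl2, 0 °C) adds the catalyst's face preference to that of the substrate and should give the 2,3-trans-3,4-epoxyflavan F1 (epoxide oxygen anti to ring B). Hydrolysis in wet THF with a trace of acid opens F1 at the benzylic C4 and leaves the C3–O bond untouched, giving 13 together with its C4 epimer, the 2,3-trans-3,4-trans diol F2. Both are oxidised at C4 as in step 10 and converge on 14.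

**Step 7.** The most likely failure is low conversion and regiochemical scatter, because the ortho vinyl group hinders the aryloxide oxygen and offers the metal a second binding site. Prolonged exposure of the doubly activated branched ether to the catalyst can also lead to re-ionisation, with drift to the linear ether and loss of enantiopurity, and the aryloxide may attack a silyl ether. Fallback, from 3 and 9 to 11: the order of the two operations is exchanged so that no vinylphenol is involved. Aldehyde 3 is converted with n-BuLi into lithium 3,5-bis(benzyloxy)-2-formylphenoxide F3, which is allylated with 9 under the same iridium catalysis to (S)-2,4-bis(benzyloxy)-6-{1-[3,4-bis(tert-butyldimethylsilyloxy)phenyl]allyloxy}benzaldehyde F4. Wittig methylenation of F4 (Ph3PCH3Br, KOtBu, THF, 0 °C) then gives 11.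

**Step 10.** The most likely failure is glycol cleavage of the cis-diol on the manganese dioxide surface, or over-oxidation of the ketol towards the flavonol on long contact; ionisation at C4 is a further loss. Fallback, from 13 to 14, by protect, oxidise, release: the equatorial C3 hydroxyl is silylated in preference to the C4 hydroxyl, which is pseudo-axial and crowded by the peri 5-benzyloxy group (Et3SiCl, imidazole, CH2Cl2, −20 °C), to give the 3-O-triethylsilyl diol F5. Dess–Martin periodinane with NaHCO3 in CH2Cl2 oxidises the remaining C4 carbinol to the 3-O-triethylsilyl ketone F6. AcOH/THF/H2O then removes the alkyl silyl ether, leaving the aryl silyl ethers, and returns 14.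

**Step 12.** The most likely failure is base-induced opening of ring C from the enolate (loss of stereochemical integrity, or onward oxidation). A second risk is carbonate-mediated loss of an aryl silyl group followed by alkylation of ring B. Fallback, from 15 to 17 with no new intermediate: Mitsunobu etherification with 3-methylbut-2-en-1-ol, PPh3 and diisopropyl azodicarboxylate in THF at 0 °C. It runs without added base and selects the most acidic phenol, O7.

**Step 1.** The most likely failure is poor control of the degree of alkylation (mono-, di- and tribenzyl ethers together) and some C-benzylation of the phloroglucinol ring. Fallback, from 1 to 3: exhaustive benzylation (BnBr in excess, K2CO3, DMF, 60 °C) to 2,4,6-tris(benzyloxy)benzaldehyde F7, followed by chelation-directed removal of one ortho benzyl group with MgBr2·OEt2 in toluene/Et2O at reflux, which returns 3.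

## Further compounds

F1 | step 9 | (2R)-5,7-bis(benzyloxy)-2-[3,4-bis(tert-butyldimethylsilyloxy)phenyl]-3,4-epoxychroman, epoxide oxygen trans to ring B | O(Cc1ccccc1)c1cc(OCc2ccccc2)c2c(c1)O[C@H](c1ccc(O[Si](C)(C)C(C)(C)C)c(O[Si](C)(C)C(C)(C)C)c1)[C@H]3O[C@H]32
F2 | step 9 | (2R,3S,4R)-5,7-bis(benzyloxy)-2-[3,4-bis(tert-butyldimethylsilyloxy)phenyl]chroman-3,4-diol (2,3-trans-3,4-trans) | O(Cc1ccccc1)c1cc(OCc2ccccc2)c2c(c1)O[C@H](c1ccc(O[Si](C)(C)C(C)(C)C)c(O[Si](C)(C)C(C)(C)C)c1)[C@@H](O)[C@@H]2O
F3 | step 7 | lithium 3,5-bis(benzyloxy)-2-formylphenoxide | [Li+].[O-]c1cc(OCc2ccccc2)cc(OCc2ccccc2)c1C=O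
F4 | step 7 | (S)-2,4-bis(benzyloxy)-6-{1-[3,4-bis(tert-butyldimethylsilyloxy)phenyl]allyloxy}benzaldehyde | O=Cc1c(OCc2ccccc2)cc(OCc2ccccc2)cc1O[C@H](c1ccc(O[Si](C)(C)C(C)(C)C)c(O[Si](C)(C)C(C)(C)C)c1)C=C
F5 | step 10 | (2R,3S,4S)-5,7-bis(benzyloxy)-2-[3,4-bis(tert-butyldimethylsilyloxy)phenyl]-3-(triethylsilyloxy)chroman-4-ol | O(Cc1ccccc1)c1cc(OCc2ccccc2)c2c(c1)O[C@H](c1ccc(O[Si](C)(C)C(C)(C)C)c(O[Si](C)(C)C(C)(C)C)c1)[C@@H](O[Si](CC)(CC)CC)[C@H]2O
F6 | step 10 | (2R,3R)-5,7-bis(benzyloxy)-2-[3,4-bis(tert-butyldimethylsilyloxy)phenyl]-3-(triethylsilyloxy)chroman-4-one | O(Cc1ccccc1)c1cc(OCc2ccccc2)c2c(c1)O[C@H](c1ccc(O[Si](C)(C)C(C)(C)C)c(O[Si](C)(C)C(C)(C)C)c1)[C@@H](O[Si](CC)(CC)CC)C2=O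
F0 | step 12 | none | none
F7 | step 1 | 2,4,6-tris(benzyloxy)benzaldehyde | O=Cc1c(OCc2ccccc2)cc(OCc2ccccc2)cc1OCc1ccccc1
A1 | alternative 1 | (2R,3R)-3,5,7,3',4'-penta-O-benzyltaxifolin | c1ccccc1COc1cc(OCc3ccccc3)c2c(c1)O[C@H](c1ccc(OCc3ccccc3)c(OCc3ccccc3)c1)[C@@H](OCc1ccccc1)C2=O
A2 | alternative 1 | (2R,3R)-2-(benzyloxy)-3-[3,4-bis(benzyloxy)phenyl]-3-[3,5-bis(benzyloxy)phenoxy]propanoic acid | c1ccccc1COc1cc(OCc3ccccc3)cc(c1)O[C@H](c1ccc(OCc3ccccc3)c(OCc3ccccc3)c1)[C@@H](OCc1ccccc1)C(=O)O
A3 | alternative 2 | 2,3-trans-3-acetoxy-5-hydroxy-4-methoxy-7-(3-methylbut-2-enyloxy)-3',4'-bis(tert-butyldimethylsilyloxy)flavan, target configuration at C2 and C3, either C4 epimer | CC(C)=CCOc1cc(O)c2c(c1)O[C@H](c1ccc(O[Si](C)(C)C(C)(C)C)c(O[Si](C)(C)C(C)(C)C)c1)[C@@H](OC(C)=O)C2OC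
A4 | alternative 2 | 2,6-dihydroxy-4-(3-methylbut-2-enyloxy)benzaldehyde | O=Cc1c(O)cc(OCC=C(C)C)cc1O
A5 | alternative 2 | (E)-2-[3,4-bis(tert-butyldimethylsilyloxy)phenyl]vinyl acetate | CC(=O)O/C=C/c1ccc(O[Si](C)(C)C(C)(C)C)c(O[Si](C)(C)C(C)(C)C)c1
A6 | alternative 3 | (2R,3R)-3,3',4'-tris-O-(tert-butyldimethylsilyl)-7-O-prenyltaxifolin | CC(C)=CCOc1cc(O)c2c(c1)O[C@H](c1ccc(O[Si](C)(C)C(C)(C)C)c(O[Si](C)(C)C(C)(C)C)c1)[C@@H](O[Si](C)(C)C(C)(C)C)C2=O
A7 | alternative 3 | (2R,3R)-5-bromo-3-(tert-butyldimethylsilyloxy)-2-[3,4-bis(tert-butyldimethylsilyloxy)phenyl]-2,3-dihydropyran-4-one | BrC1=CO[C@H](c2ccc(O[Si](C)(C)C(C)(C)C)c(O[Si](C)(C)C(C)(C)C)c2)[C@@H](O[Si](C)(C)C(C)(C)C)C1=O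
A8 | alternative 3 | 1-methoxy-1-(trimethylsilyloxy)-3-(3-methylbut-2-enyloxy)buta-1,3-diene | C=C(OCC=C(C)C)C=C(OC)O[Si](C)(C)C
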